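Everything rests on cutting the C4–C4a aryl ketone bond of ring C. An acylium ion, tethered to ring A through O1 and the finished C2 stereocentre, attacks the arene and so closes ring C and makes the only new skeletal bond in one operation, with C2 carried through untouched. The step exploits ring A: C4a is ortho to O1 and to the C5 oxygen and para to the C7 oxygen, and while C8 is still unsubstituted the two carbons ortho to O1 are equivalent, so no regiochemistry has to be chosen. The precursor is an (R)-3-aryloxy-3-phenylpropanoic acid with a 3,5-bis(benzyloxy)-4-methylphenyl ether, made by Mitsunobu inversion; the C8 side chain is attached last.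

Key step: step 6

Assumption: flavanone numbering is used (C1′ is the side-chain carbon on C8, and the target is 2R,1′S); the step 9 catalyst is whichever of the two pseudoenantiomeric cinchona squaramides gives the configuration drawn.

Step 1
Reactants: 1 3,5-dihydroxy-4-methylbenzoic acid
Product: 3 3,5-bis(benzyloxy)-4-methylbenzoic acid, via benzyl ester 2 (not isolated)
Conditions: BnBr (3.3 equiv), K2CO3, DMF, 60 °C; crude ester then NaOH, MeOH/THF/H2O, 60 °C; HCl to pH 2
Reagents that add atoms: benzyl bromide, BrCc1ccccc1; sodium hydroxide, [Na+].[OH-]
Why: Williamson benzylation of both phenols and the carboxylate, then saponification of the benzyl ester alone, should return the acid because aryl benzyl ethers are inert to hydroxide.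

Step 2
Reactants: 3 3,5-bis(benzyloxy)-4-methylbenzoic acid
Product: 4 1-[3,5-bis(benzyloxy)-4-methylphenyl]ethan-1-one
Conditions: MeLi (2.3 equiv), THF, 0 °C; inverse quench into cold 1 M HCl
Reagents that add atoms: methyllithium, [Li]C
Why: Organolithium ketone synthesis from a carboxylic acid, in which methyllithium adds to the lithium carboxylate to give a geminal dilithium diolate that cannot take up a second methyl group and collapses to the methyl ketone only on acidic quench.

Step 3
Reactants: 4 1-[3,5-bis(benzyloxy)-4-methylphenyl]ethan-1-one
Product: 6 3,5-bis(benzyloxy)-4-methylphenol, via aryl acetate 5 (not isolated)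
Conditions: mCPBA (1.5 equiv), TFA (cat.), CH2Cl2, rt; then K2CO3 (cat.), MeOH, rt
Reagents that add atoms: 3-chloroperoxybenzoic acid, OOC(=O)c1cccc(Cl)c1
Why: Baeyer–Villiger oxidation of an aryl methyl ketone, in which aryl migrates in preference to methyl in the Criegee intermediate, should give the aryl acetate and mild methanolysis then frees the phenol; the ketone is preferred to the corresponding aldehyde, which without ortho or para oxygen would mainly lose hydride and end as the benzoic acid.

Step 4
Reactants: 6 3,5-bis(benzyloxy)-4-methylphenol, 7 ethyl (S)-3-hydroxy-3-phenylpropanoate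
Product: 8 ethyl (3R)-3-[3,5-bis(benzyloxy)-4-methylphenoxy]-3-phenylpropanoate
Conditions: PPh3, DIAD, THF, 0 °C → rt
Reagents that add atoms: none
Why: Mitsunobu etherification, in which the unhindered phenol displaces the oxyphosphonium of the benzylic alcohol by SN2, so the (S) carbinol centre is inverted to the (R) aryl ether that becomes C2.

Step 5
Reactants: 8 ethyl (3R)-3-[3,5-bis(benzyloxy)-4-methylphenoxy]-3-phenylpropanoate
Product: 9 (3R)-3-[3,5-bis(benzyloxy)-4-methylphenoxy]-3-phenylpropanoic acid
Conditions: LiOH·H2O, THF/H2O, 0 °C → rt; 1 M HCl to pH 3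
Reagents that add atoms: lithium hydroxide, [Li+].[OH-]
Why: Ester saponification at low temperature, where E1cB loss of the electron-rich and therefore poorly leaving aryloxide should stay slow and the benzylic stereocentre, which carries no acidic hydrogen, is not touched.

Step 6
Reactants: 9 (3R)-3-[3,5-bis(benzyloxy)-4-methylphenoxy]-3-phenylpropanoic acid
Product: 11 (2R)-5,7-bis(benzyloxy)-6-methyl-2-phenylchroman-4-one, via acid chloride 10 (not isolated)
Conditions: (COCl)2, DMF (cat.), CH2Cl2, 0 °C → rt, evaporate; SnCl4 (1.1 equiv), CH2Cl2, −78 °C; cold aq. NaHCO3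
Reagents that add atoms: none
Why: Oxalyl chloride with catalytic DMF converts the acid into acid chloride 10 through the chloroiminium reagent, SnCl4 then abstracts chloride to give an acylium ion (or its tight complex) that is attacked by the ring A carbon ortho to the ether oxygen, and loss of a proton from the arenium ion gives the aryl ketone. The closest known reaction type is the intramolecular Friedel–Crafts acylation of 3-aryloxypropanoic acids to chroman-4-ones, including 3-aryloxy-3-arylpropanoic acids made by Mitsunobu etherification. Ring C closes in a six-membered mode, exo at the acylium carbon with the arene C4a–C8a bond inside the new ring, forming C4–C4a. No stereocentre is created, since C2 comes from step 4 and takes no part in the bond-forming event. The step needs site selectivity and retention of configuration: the site is fixed because the attacked carbon is ortho to O1, ortho to one benzyloxy group and para to the other, and its counterpart across the symmetric aryl ether is identical. Configuration should hold because the strongly activated ring allows acylation at −78 °C, below the point where SnCl4 would ionise the benzylic C2–O1 bond or open the ether by elimination, and the electron-poor acyl group in the β position disfavours that ionisation further.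

Step 7
Reactants: 11 (2R)-5,7-bis(benzyloxy)-6-methyl-2-phenylchroman-4-one
Product: 12 (2R)-5,7-dihydroxy-6-methyl-2-phenylchroman-4-one
Conditions: H2 (1 atm), 10% Pd/C, EtOAc, rt, stopped at full conversion
Reagents that add atoms: none
Why: Catalytic hydrogenolysis should cleave the two primary benzyl aryl ethers much faster than the secondary, ring-held C2–O1 bond or the hydrogen-bonded C4 ketone, and the neutral medium avoids the base-induced opening to the chalcone that would racemise C2.

Step 8
Reactants: 13 syncarpic acid (2,2,4,4-tetramethylcyclohexane-1,3,5-trione), 14 3-methylbutanal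
Product: 16 2,2,4,4-tetramethyl-6-(3-methylbutylidene)cyclohexane-1,3,5-trione, via Mannich base 15 (not isolated)
Conditions: piperidine (1.0 equiv), CH2Cl2, rt; then 1 M HCl wash, dry, use at once
Reagents that add atoms: none
Why: Knoevenagel condensation run through the piperidine Mannich base, which holds the reactive alkylidene back until all syncarpic acid is consumed and so prevents a second syncarpic acid from adding, after which acid removes piperidine by elimination to release the symmetric alkylidene trione, which has no alkene geometry to control.

Step 9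
Reactants: 12 (2R)-5,7-dihydroxy-6-methyl-2-phenylchroman-4-one, 16 2,2,4,4-tetramethyl-6-(3-methylbutylidene)cyclohexane-1,3,5-trione
Product: 17 (2R)-5,7-dihydroxy-8-[(1S)-1-(2-hydroxy-3,3,5,5-tetramethyl-4,6-dioxocyclohex-1-en-1-yl)-3-methylbutyl]-6-methyl-2-phenylchroman-4-one
Conditions: cinchona-derived squaramide (9-amino-9-deoxy-epi-quinine or 9-amino-9-deoxy-epi-quinidine N-[3,5-bis(trifluoromethyl)phenyl]squaramide, 10 mol%; pseudoenantiomer chosen for the 1′S configuration of 17), CH2Cl2, −20 °C; dilute HCl wash; chromatography
Reagents that add atoms: none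
Why: Friedel–Crafts-type Michael addition of a phloroglucinol nucleus to an alkylidene syncarpic acid, a coupling known in catalytic asymmetric form for acylphloroglucinols, in which C8 (the only open position of ring A, activated by O1 and the 7-OH) adds to the β-carbon of the doubly activated alkylidene while the squaramide NH pair binds the two flanking carbonyls and the quinuclidine nitrogen binds the 7-OH, so the catalyst and not the remote C2 centre selects the alkene face and sets the (1S) side-chain centre, the adduct resting as the hydrogen-bonded enol.

Compound list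
1 | 3,5-dihydroxy-4-methylbenzoic acid | Cc1c(O)cc(C(=O)O)cc1O | starting material
2 | benzyl 3,5-bis(benzyloxy)-4-methylbenzoate | Cc1c(OCc2ccccc2)cc(C(=O)OCc2ccccc2)cc1OCc1ccccc1 | intermediate
3 | 3,5-bis(benzyloxy)-4-methylbenzoic acid | Cc1c(OCc2ccccc2)cc(C(=O)O)cc1OCc1ccccc1 | intermediate
4 | 1-[3,5-bis(benzyloxy)-4-methylphenyl]ethan-1-one | Cc1c(OCc2ccccc2)cc(C(C)=O)cc1OCc1ccccc1 | intermediate
5 | 3,5-bis(benzyloxy)-4-methylphenyl acetate | Cc1c(OCc2ccccc2)cc(OC(C)=O)cc1OCc1ccccc1 | intermediate
6 | 3,5-bis(benzyloxy)-4-methylphenol | Cc1c(OCc2ccccc2)cc(O)cc1OCc1ccccc1 | intermediate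
7 | ethyl (S)-3-hydroxy-3-phenylpropanoate | CCOC(=O)C[C@H](O)c1ccccc1 | starting material
8 | ethyl (3R)-3-[3,5-bis(benzyloxy)-4-methylphenoxy]-3-phenylpropanoate | Cc1c(OCc2ccccc2)cc(O[C@@H](c2ccccc2)CC(=O)OCC)cc1OCc1ccccc1 | intermediate
9 | (3R)-3-[3,5-bis(benzyloxy)-4-methylphenoxy]-3-phenylpropanoic acid | Cc1c(OCc2ccccc2)cc(O[C@@H](c2ccccc2)CC(=O)O)cc1OCc1ccccc1 | intermediate
10 | (3R)-3-[3,5-bis(benzyloxy)-4-methylphenoxy]-3-phenylpropanoyl chloride | Cc1c(OCc2ccccc2)cc(O[C@@H](c2ccccc2)CC(=O)Cl)cc1OCc1ccccc1 | intermediate
11 | (2R)-5,7-bis(benzyloxy)-6-methyl-2-phenylchroman-4-one | Cc1c(OCc3ccccc3)c2c(cc1OCc1ccccc1)O[C@@H](c1ccccc1)CC2=O | intermediate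
12 | (2R)-5,7-dihydroxy-6-methyl-2-phenylchroman-4-one | Cc1c(O)c2c(cc1O)O[C@@H](c1ccccc1)CC2=O | intermediate
13 | syncarpic acid (2,2,4,4-tetramethylcyclohexane-1,3,5-trione) | CC1(C)C(=O)CC(=O)C(C)(C)C1=O | starting material
14 | 3-methylbutanal | CC(C)CC=O | starting material
15 | 3-hydroxy-4,4,6,6-tetramethyl-2-[3-methyl-1-(piperidin-1-yl)butyl]cyclohex-2-ene-1,5-dione (racemic Mannich base) | CC(C)CC(N1CCCCC1)C1=C(O)C(C)(C)C(=O)C(C)(C)C1=O | intermediate
16 | 2,2,4,4-tetramethyl-6-(3-methylbutylidene)cyclohexane-1,3,5-trione | CC(C)CC=C1C(=O)C(C)(C)C(=O)C(C)(C)C1=O | intermediate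
17 | (2R)-5,7-dihydroxy-8-[(1S)-1-(2-hydroxy-3,3,5,5-tetramethyl-4,6-dioxocyclohex-1-en-1-yl)-3-methylbutyl]-6-methyl-2-phenylchroman-4-one | Cc1c(O)c2c(c([C@H](CC(C)C)C3=C(O)C(C)(C)C(=O)C(C)(C)C3=O)c1O)O[C@@H](c1ccccc1)CC2=O | target

Total step count: 9. Longest linear sequence: 8 steps (steps 1 to 7 and step 9, from 1 to 17); step 8 is a one-step side branch.

Steps most likely to fail

Step 9. The risk is poor facial selectivity at the alkylidene, because the catalyst has to decide the C1′ configuration without help from the remote C2 centre. The amine of the catalyst may also isomerise the acceptor or slowly open ring C. The fallback gives up catalyst control. It sets out from 12 and 16, which would be combined without a chiral catalyst (THF, rt, catalytic Et3N if needed) in the known biomimetic manner, to give the target together with the (2R,1′R) epimer F1. The two diastereomers would be separated by preparative HPLC and the route is rejoined at 17. F1 could be resubmitted to the amine conditions if retro-Michael equilibration proves accessible.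

Step 6. The risk is erosion of configuration at C2, either by Lewis-acid ionisation of the benzylic C2–O1 bond or by elimination to a cinnamoyl species and unselective re-closure. Loss of the benzyl ether peri to the new ketone is a further risk. The fallback builds ring C in a different order and sets C2 by a catalyst. It sets out from 6, which would be C-acetylated ortho to the hydroxyl (Ac2O, BF3·OEt2; both ortho sites are equivalent) to give 1-[2,4-bis(benzyloxy)-6-hydroxy-3-methylphenyl]ethan-1-one F2. Condensation with DMF dimethyl acetal would give the enaminone (E)-1-[2,4-bis(benzyloxy)-6-hydroxy-3-methylphenyl]-3-(dimethylamino)prop-2-en-1-one F3. Acid would close this to 5,7-bis(benzyloxy)-6-methyl-4H-chromen-4-one F4. Enantioselective conjugate addition of phenylboronic acid, with Pd(OCOCF3)2 and the enantiomer of the tert-butyl pyridine–oxazoline ligand that delivers the 2R product, would then return to the route at 11.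

Step 7. The risk is over-reduction: hydrogenolysis of the benzylic C2–O1 bond with opening of ring C, or reduction of the C4 ketone, before both benzyl ethers are gone. The fallback is a non-reductive dealkylation. It sets out from 11, which would be treated with BCl3 and pentamethylbenzene as benzyl cation scavenger in CH2Cl2 at −78 °C, and comes back at 12; this fallback makes no new compound (F0).

Further compounds
F1 | step 9 | (2R)-5,7-dihydroxy-8-[(1R)-1-(2-hydroxy-3,3,5,5-tetramethyl-4,6-dioxocyclohex-1-en-1-yl)-3-methylbutyl]-6-methyl-2-phenylchroman-4-one | Cc1c(O)c2c(c([C@@H](CC(C)C)C3=C(O)C(C)(C)C(=O)C(C)(C)C3=O)c1O)O[C@@H](c1ccccc1)CC2=O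
F2 | step 6 | 1-[2,4-bis(benzyloxy)-6-hydroxy-3-methylphenyl]ethan-1-one | CC(=O)c1c(O)cc(OCc2ccccc2)c(C)c1OCc1ccccc1
F3 | step 6 | (E)-1-[2,4-bis(benzyloxy)-6-hydroxy-3-methylphenyl]-3-(dimethylamino)prop-2-en-1-one | CN(C)/C=C/C(=O)c1c(O)cc(OCc2ccccc2)c(C)c1OCc1ccccc1
F4 | step 6 | 5,7-bis(benzyloxy)-6-methyl-4H-chromen-4-one | Cc1c(OCc2ccccc2)cc2occc(=O)c2c1OCc1ccccc1
F0 | step 7 | none | none
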